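I read the solid first. You wanted a quick number, so here is mine against your forecast.

| setting | spring | noon | epsilon | gamma |
|---|---|---|---|---|
| solid electrophile | 1 mM | 1 mM | 1.0 mM | 1.0 mM |
| nucleophile | 3 mM | 3 mM | 3.00 mM | 3.00 mM |
| free base | 1 mM | 1.9 mM | 1.20 mM | 2.40 mM |
| protic impurity | 0.020 mM | 0.020 mM | 0.0200 mM | 0.0200 mM |
| remark | run made earlier | run made earlier |  |  |
| time |  |  | 3.0 min | 3.0 min |

- spring (time / s: solid electrophile / %, target / %): 12.0: 69, 0; 30.0: 54, 6; 60.0: 46, 10; 90.0: 40, 15; 120: 32, 19
- noon (time / s: solid electrophile / %, target / %): 10.0: 72, 1; 20.0: 60, 1; 40.0: 50, 6; 60.0: 46, 10; 120: 27, 13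

(each reading ± 1.5 percentage points)

- the numbers in the tables scatter with a standard deviation of 1.5 percentage points
- at the start none of the solid electrophile is in solution
- what has only dissolved of solid electrophile counts as not reacted

1. part of the solid electrophile that has reacted (what has only dissolved counts as not reacted) at the end, epsilon
2. part of the solid electrophile that has reacted (what has only dissolved counts as not reacted) at the end, gamma
3. what raising the concentration of free base from its lowest to its highest value here does to the part of the solid electrophile that has reacted (what has only dissolved counts as not reacted) (changes below 5 percentage points count as none) (no change / it rises / it falls)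

1. From 30.0 s to 120 s the spring readings of the solid fell close to a straight line, as a fraction of the charge at 0.147 min⁻¹. The noon solid fell 0.172 min⁻¹ from 40.0 s to 120 s, with nearly twice the base. I judged that gap to lie within the scatter and saw no base effect.

2. I averaged the two: 0.160 min⁻¹. I called this the drain, the fraction of the charge leaving the solid per minute once the dissolved level stands still, a pseudo-zero-order rate.

3. Over the first 12.0 s the spring solid fell 1.55 min⁻¹, ten times the drain. I took that burst as dissolving, and the later line as reaction, with solid replacing what reacts.

4. Running the line back from 60.0 s put the dissolved level at 38.0 %. My estimate for 3.0 min was 47.9 % in both epsilon and gamma, which leaves 14.1 % as solid in my reckoning, so I expected the line to last. I expected no change with base.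

5. Your forecast said 28 %, 26 % and no change, holding that “target is the best measure of reacted material”. My figure is higher; on the trend we agree.

6. The flask gave 41.8 % in epsilon, 42.2 % in gamma: no change, a shift of 0.43 percentage points.

    nucleophile + acid set free ⇌ protonated nucleophile, settled at all times (K = 11000 M⁻¹)
    solid electrophile ⇌ electrophile, rate k2*(cs2 - [electrophile]) while solid is left; crystals form when [electrophile] > cs2 (solubility = 0.430 mM, k = 0.110 s⁻¹)
    acid set free + free base ⇌ salt of the base (K = 8.40 × 10⁵ M⁻¹, k = 990 M⁻¹ s⁻¹)
    free base + target → over-reaction product (k = 10.0 M⁻¹ s⁻¹)
    protic impurity + free base → quenched reagent (k = 380 M⁻¹ s⁻¹)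
    electrophile + nucleophile → acid set free + target (k = 2.20 M⁻¹ s⁻¹)

In epsilon, electrophile was made 2.46 times as fast as it was used at 0.372 min and 1.01 times at 3.00 min, and it stood at 40.8 % of the charge at 1.50 min and 40.9 % at 3.00 min. From 1.50 min to 3.00 min the epsilon solid fell 0.142 min⁻¹, beside my drain of 0.160 min⁻¹. Shared over the neighbour flask's 1.7 mM charge of solid, the drain makes 28.2 % in 3.0 min, and that flask reacted 24.6 %.

The data were generated by integration from invented constants, and the scatter is random.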